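**Strategy**

Both halves are cut from commercial pristimerin. Everything rests on disconnecting the 1,4-benzodioxane at the aryl ether bond between C3 of aromatic ring A and the oxygen on C4' of ring A' of the quinoid half. The oxygen that pristimerin carries at C3 is not kept: it becomes a triflate, and the key step, a palladium-catalysed intramolecular etherification, replaces it by the tertiary C4' hydroxyl and closes the dioxane ring in one operation. The precursor is a seco compound in which O2 of ring A already sits on the ketal carbon C3' (hemiketal oxygen capped as methyl ether) beside the free C4' alcohol; the ortho pair C2–O/C3–OTf of ring A is the feature exploited.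

Key step: step 8

**Remarks on the chemistry (assumptions)**

- Celastroid (24-nor-D:A-friedooleanane) numbering is used; unprimed atoms belong to the aromatic half, primed atoms to the quinoid half.
- Pristimerin (1) is taken as a purchasable starting material.
- Heteroatom nucleophiles are taken to add to C6 of pristimerin-type quinone methides on the β face (syn to the C9 methyl); the fallback for step 2 covers the opposite case.
- The cis-fused hemiketal at C3' (as in the target) is taken to be the epimer reached when the hemiketal equilibrates; the C3' configuration of 12 and 13 is therefore provisional.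

**Route**

Step 1
Reactants: 1 pristimerin
Product: 2 pristimerin 3-O-triflate
Conditions: PhNTf2, Et3N, DMAP (cat.), CH2Cl2, 0 °C to rt
Reagents that add atoms: N-phenyl-bis(trifluoromethanesulfonimide) O=S(=O)(N(c1ccccc1)S(=O)(=O)C(F)(F)F)C(F)(F)F
Why: The enol hydroxyl at C3 is the only O–H of the quinone methide, so O-sulfonylation (enol triflation) marks this oxygen for later departure and leaves C2 as the carbonyl that becomes the free phenol.

Step 2
Reactants: 2 pristimerin 3-O-triflate
Product: 5 fragment A (methyl 8β-H-2-hydroxy-3-triflyloxy-24-nor-D:A-friedooleana-1,3,5(10),6-tetraen-29-oate), via C6 tosylhydrazine adduct 3 (not isolated), via allylic diazene 4 (not isolated)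
Conditions: TsNHNH2, AcOH (cat.), THF, 0 °C to rt; then NaOAc, 65 °C
Reagents that add atoms: none
Why: Proposed new method: the hydrazide NH2 should add 1,6 to C6 of the quinone methide (driven by aromatisation of ring A), acetate then expels sulfinate from the N-alkyl-N'-tosylhydrazine to give the allylic diazene, and its retro-ene loss of N2 moves the double bond to C6=C7 while delivering hydrogen to C8 on the face that carries nitrogen at C6 (β, see remarks), which sets 8β-H; the closest known reaction types are 1,6-additions of nitrogen nucleophiles to p-quinone methides and the allylic diazene rearrangement in the alkene-walk reduction of enone tosylhydrazones.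

Step 3
Reactants: 1 pristimerin
Product: 6 3-O-methylpristimerin
Conditions: MeI, K2CO3, acetone, rt
Reagents that add atoms: iodomethane CI
Why: Williamson O-alkylation of the acidic diosphenol hydroxyl turns the enol into the methyl enol ether that later becomes the ketal methyl group.

Step 4
Reactants: 6 3-O-methylpristimerin
Product: 7 2-O-acetyl-3-O-methylpristimerol (ring A aromatic, C6H2, 7-ene)
Conditions: Zn, Ac2O, AcOH, NaOAc, 40 °C
Reagents that add atoms: acetic anhydride CC(=O)OC(C)=O
Why: Reductive acetylation: zinc reduces the quinone methide by two electrons with protonation at C6, and the C2 phenoxide is trapped as the acetate, which protects the phenol during the radical hydrogenation.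

Step 5
Reactants: 7 2-O-acetyl-3-O-methylpristimerol
Product: 8 2-O-acetyl-3-O-methyl-7,8-dihydropristimerol (8α-H)
Conditions: Mn(dpm)3 (dpm = 2,2,6,6-tetramethylheptane-3,5-dionate, 10 mol %), PhSiH3, t-BuOOH, i-PrOH, rt
Reagents that add atoms: none
Why: Metal hydride hydrogen atom transfer hydrogenation (Mukaiyama type) adds a hydrogen atom to C7, and the tertiary C8 radical takes up hydrogen on the α face, away from the axial C9 and C14 methyls, which is also the more stable trans B/C junction (8α-H).

Step 6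
Reactants: 8 2-O-acetyl-3-O-methyl-7,8-dihydropristimerol
Product: 10 fragment B (3-O-methyl-7,8-dihydropristimerin, 8α-H quinone methide), via phenol 9 (not isolated)
Conditions: NH3, MeOH, rt, argon; evaporate; then Ag2O, CH2Cl2, rt, filter
Reagents that add atoms: none
Why: Ammonolysis frees the C2 phenol, and Ag2O dehydrogenates the 4-alkyl-2-methoxyphenol across O2–H/C6–H to the p-quinone methide under neutral conditions, which avoids tautomerisation to the C6=C7 styrenyl phenol.

Step 7
Reactants: 10 fragment B; 5 fragment A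
Product: 12 seco precursor (3'β-aryloxy-3'α-methoxy-4'α-hydroxy ketal; aryl = fragment A bound through O2, C3–OTf intact), via methoxy epoxide 11 (not isolated)
Conditions: dimethyldioxirane, acetone/CH2Cl2, −40 °C; volatiles removed cold; then 5, ZnCl2, THF, −78 to 0 °C
Reagents that add atoms: dimethyldioxirane CC1(C)OO1
Why: The dioxirane epoxidises the electron-rich enol ether bond C3'=C4' on the α face, anti to the axial C9' methyl, which fixes C4' (oxygen α), and the alkoxy epoxide is then opened at the acetal carbon C3' by the phenol of 5 with inversion (glycal-epoxide type glycosylation), leaving the tertiary C4' hydroxyl free.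

Step 8
Reactants: 12 seco precursor
Product: 13 O-methyl ketal of the target (trans-fused: 3'α-OMe, 3'β-O2, 4'α-O3)
Conditions: Pd2(dba)3 (dba = dibenzylideneacetone, 5 mol %), 2-(di-tert-butylphosphino)-1,1'-binaphthyl (12 mol %), Cs2CO3, toluene, 80 °C
Reagents that add atoms: none
Why: Zerovalent palladium inserts into the C3–OTf bond of ring A, carbonate deprotonates the C4' hydroxyl, and the resulting seven-membered aryl(alkoxo) complex of divalent palladium undergoes C–O reductive elimination. The closest known reaction is the Buchwald–Hartwig intramolecular etherification of ortho-functionalised aryl ethers to 1,4-benzodioxanes, which works best with tertiary alcohols. The six-membered dioxane ring is closed in a 6-exo sense, the oxygen entering at C3 ipso to the leaving group. No stereocentre is formed; C4' (set in step 7), C8 and C8' are untouched, and the trans relation of O2 and O4' is accommodated by the diequatorial half-chair of ring A'. The step needs O4' to react in preference to any other oxygen and reductive elimination to outrun β-hydride elimination and triflyl transfer: O4' is the only free hydroxyl because the hemiketal oxygen is capped as methyl ether (so a five-membered dioxole closure is excluded), C4' bears no hydrogen, and intramolecular sulfonyl transfer is geometrically disfavoured while the weak base keeps the alkoxide concentration low.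

Step 9
Reactants: 13 O-methyl ketal of the target
Product: 14 target CNP0271025.2
Conditions: HCl (1 M aq.), THF, rt to 40 °C
Reagents that add atoms: water O
Why: Acid hydrolysis of the methyl ketal passes through the cyclic C3' oxocarbenium ion and the ring-chain equilibrium of the hemiketal, which should settle on the cis-fused hemiketal (O2 and O4' both α, 3'-OH β) favoured by the anomeric effect and the hydrogen bond to the C2' ketone, while C4' is untouched.

**Compound list**

1 | pristimerin, methyl (20α)-3-hydroxy-2-oxo-24-nor-D:A-friedooleana-1(10),3,5,7-tetraen-29-oate | COC(=O)[C@]1(C)CC[C@]2(C)CC[C@]3(C)C4=CC=C5C(C)=C(O)C(=O)C=C5[C@]4(C)CC[C@@]3(C)[C@@H]2C1 | starting material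

2 | pristimerin 3-O-triflate (enol oxygen at C3 carries SO2CF3) | COC(=O)[C@]1(C)CC[C@]2(C)CC[C@]3(C)C4=CC=C5C(C)=C(OS(=O)(=O)C(F)(F)F)C(=O)C=C5[C@]4(C)CC[C@@]3(C)[C@@H]2C1 | intermediate

3 | methyl 2-hydroxy-6β-(2-tosylhydrazinyl)-3-triflyloxy-24-nor-D:A-friedooleana-1,3,5(10),7-tetraen-29-oate | COC(=O)[C@]1(C)CC[C@]2(C)CC[C@]3(C)C4=C[C@@H](NNS(=O)(=O)c6ccc(C)cc6)c5c(cc(O)c(OS(=O)(=O)C(F)(F)F)c5C)[C@]4(C)CC[C@@]3(C)[C@@H]2C1 | intermediate (not isolated)

4 | methyl 6β-diazenyl-2-hydroxy-3-triflyloxy-24-nor-D:A-friedooleana-1,3,5(10),7-tetraen-29-oate | COC(=O)[C@]1(C)CC[C@]2(C)CC[C@]3(C)C4=C[C@@H](N=N)c5c(cc(O)c(OS(=O)(=O)C(F)(F)F)c5C)[C@]4(C)CC[C@@]3(C)[C@@H]2C1 | intermediate (not isolated)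

5 | fragment A, methyl 8β-H-2-hydroxy-3-triflyloxy-24-nor-D:A-friedooleana-1,3,5(10),6-tetraen-29-oate | COC(=O)[C@]1(C)CC[C@]2(C)CC[C@]3(C)[C@@H]4C=Cc5c(cc(O)c(OS(=O)(=O)C(F)(F)F)c5C)[C@]4(C)CC[C@@]3(C)[C@@H]2C1 | intermediate

6 | 3-O-methylpristimerin (methyl enol ether of the quinone methide) | COC(=O)[C@]1(C)CC[C@]2(C)CC[C@]3(C)C4=CC=C5C(C)=C(OC)C(=O)C=C5[C@]4(C)CC[C@@]3(C)[C@@H]2C1 | intermediate

7 | methyl 2-acetoxy-3-methoxy-24-nor-D:A-friedooleana-1,3,5(10),7-tetraen-29-oate | COC(=O)[C@]1(C)CC[C@]2(C)CC[C@]3(C)C4=CCc5c(C)c(OC)c(OC(C)=O)cc5[C@]4(C)CC[C@@]3(C)[C@@H]2C1 | intermediate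

8 | methyl 8α-H-2-acetoxy-3-methoxy-24-nor-D:A-friedooleana-1,3,5(10)-trien-29-oate | COC(=O)[C@]1(C)CC[C@]2(C)CC[C@]3(C)[C@H]4CCc5c(C)c(OC)c(OC(C)=O)cc5[C@]4(C)CC[C@@]3(C)[C@@H]2C1 | intermediate

9 | methyl 8α-H-2-hydroxy-3-methoxy-24-nor-D:A-friedooleana-1,3,5(10)-trien-29-oate | COC(=O)[C@]1(C)CC[C@]2(C)CC[C@]3(C)[C@H]4CCc5c(C)c(OC)c(O)cc5[C@]4(C)CC[C@@]3(C)[C@@H]2C1 | intermediate (not isolated)

10 | fragment B, methyl 8α-H-3-methoxy-2-oxo-24-nor-D:A-friedooleana-1(10),3,5-trien-29-oate | COC(=O)[C@]1(C)CC[C@]2(C)CC[C@]3(C)[C@H]4CC=C5C(C)=C(OC)C(=O)C=C5[C@]4(C)CC[C@@]3(C)[C@@H]2C1 | intermediate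

11 | methyl 8α-H-3α,4α-epoxy-3β-methoxy-2-oxo-24-nor-D:A-friedooleana-1(10),5-dien-29-oate | COC(=O)[C@]1(C)CC[C@]2(C)CC[C@]3(C)[C@H]4CC=C5[C@]6(C)O[C@]6(OC)C(=O)C=C5[C@]4(C)CC[C@@]3(C)[C@@H]2C1 | intermediate (not isolated)

12 | seco precursor: ring A' is a 4'α-hydroxy-3'α-methoxy-2'-oxo-1'(10'),5'-diene whose C3' carries, β, the C2 oxygen of fragment A; aryl C3–OTf intact | COC(=O)[C@]1(C)CC[C@]2(C)CC[C@]3(C)[C@@H]4C=Cc5c(cc(O[C@@]6(OC)C(=O)C=C7C(=CC[C@H]8[C@@]7(C)CC[C@@]9(C)[C@@H]%10C[C@](C)(C(=O)OC)CC[C@]%10(C)CC[C@]89C)[C@]6(C)O)c(OS(=O)(=O)C(F)(F)F)c5C)[C@]4(C)CC[C@@]3(C)[C@@H]2C1 | intermediate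

13 | O-methyl ketal of the target, trans-fused dioxane (3'α-OMe, 3'β-O2, 4'α-O3) | COC(=O)[C@]1(C)CC[C@]2(C)CC[C@]3(C)[C@@H]4C=Cc5c(cc6c(c5C)O[C@@]5(C)C7=CC[C@H]8[C@@](C)(CC[C@@]9(C)[C@@H]%10C[C@](C)(C(=O)OC)CC[C@]%10(C)CC[C@]89C)C7=CC(=O)[C@]5(OC)O6)[C@]4(C)CC[C@@]3(C)[C@@H]2C1 | intermediate

14 | CNP0271025.2 | COC(=O)[C@]1(C)CC[C@]2(C)CC[C@]3(C)[C@@H]4C=Cc5c(cc6c(c5C)O[C@@]5(C)C7=CC[C@H]8[C@@](C)(CC[C@@]9(C)[C@@H]%10C[C@](C)(C(=O)OC)CC[C@]%10(C)CC[C@]89C)C7=CC(=O)[C@@]5(O)O6)[C@]4(C)CC[C@@]3(C)[C@@H]2C1 | target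

**Step count and risks**

Total step count: 9. Longest linear sequence: 7 steps (steps 3 to 9 from pristimerin).

Steps most likely to fail:

1. Step 2 (proposed new method). The hydrazide may attack the α face of C6, or add reversibly without face control, so that the diazene delivers hydrogen to the wrong face of C8. The fallback places the nitrogen by hydride delivery, using the known alkene-walk reduction of an enone tosylhydrazone. It sets out from 2. Compound 2 is hydrated at C6 (H2O, NaHCO3, THF) to the 6α-hydroxy compound F1 and oxidised with MnO2 to the 6-ketone F2. Condensation with TsNHNH2 gives the tosylhydrazone F3, which is reduced with catecholborane; hydride attack on C6=N from the same α face puts nitrogen on the β face. The fallback returns to the route at 3, which loses sulfinate and N2 as in step 2 to give 5.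

2. Step 8 (key step). Retro-aldol opening of ring A' or intermolecular loss of the triflyl group under the basic conditions may outrun C–O reductive elimination. The fallback closes the dioxane by the biomimetic hetero-Diels–Alder reaction, which forms the two alkyl C–O bonds instead. It sets out from 5 and 10. The triflate of 5 is cleaved with Et4NOH to the catechol F4, which is oxidised with Ag2O at low temperature to the o-quinone F5. F5 is trapped in situ by the enol ether bond of 10 on its α face to give the cis-fused methyl ketal F6, the C3' epimer of 13. The conditions of step 9 convert F6 into 14, where the fallback rejoins the route.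

3. Step 7. The methoxy epoxide may open at the allylic carbon C4', or rearrange, before the weakly nucleophilic phenol captures it at C3'. The fallback uses an isolable ketal as the C3' electrophile. It sets out from 10, which is oxidised with dimethyldioxirane in methanol, where solvent capture at C3' is fast, to the dimethyl ketal alcohol F7. F7 and phenol 5 are joined by Lewis acid-mediated transketalisation through the C3' oxocarbenium ion (BF3·OEt2, 4 Å molecular sieves, CH2Cl2, −40 °C), returning to the route at 12.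

**Further compounds**

F1 | step 2 | methyl 2,6α-dihydroxy-3-triflyloxy-24-nor-D:A-friedooleana-1,3,5(10),7-tetraen-29-oate | COC(=O)[C@]1(C)CC[C@]2(C)CC[C@]3(C)C4=C[C@H](O)c5c(cc(O)c(OS(=O)(=O)C(F)(F)F)c5C)[C@]4(C)CC[C@@]3(C)[C@@H]2C1
F2 | step 2 | methyl 2-hydroxy-6-oxo-3-triflyloxy-24-nor-D:A-friedooleana-1,3,5(10),7-tetraen-29-oate | COC(=O)[C@]1(C)CC[C@]2(C)CC[C@]3(C)C4=CC(=O)c5c(cc(O)c(OS(=O)(=O)C(F)(F)F)c5C)[C@]4(C)CC[C@@]3(C)[C@@H]2C1
F3 | step 2 | C6 tosylhydrazone of F2 | COC(=O)[C@]1(C)CC[C@]2(C)CC[C@]3(C)C4=CC(=NNS(=O)(=O)c6ccc(C)cc6)c5c(cc(O)c(OS(=O)(=O)C(F)(F)F)c5C)[C@]4(C)CC[C@@]3(C)[C@@H]2C1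
F4 | step 8 | methyl 8β-H-2,3-dihydroxy-24-nor-D:A-friedooleana-1,3,5(10),6-tetraen-29-oate | COC(=O)[C@]1(C)CC[C@]2(C)CC[C@]3(C)[C@@H]4C=Cc5c(cc(O)c(O)c5C)[C@]4(C)CC[C@@]3(C)[C@@H]2C1
F5 | step 8 | methyl 8β-H-2,3-dioxo-24-nor-D:A-friedooleana-1(10),4,6-trien-29-oate (o-quinone) | COC(=O)[C@]1(C)CC[C@]2(C)CC[C@]3(C)[C@@H]4C=CC5=C(C)C(=O)C(=O)C=C5[C@]4(C)CC[C@@]3(C)[C@@H]2C1
F6 | step 8 | cis-fused O-methyl ketal of the target (3'β-OMe, 3'α-O2, 4'α-O3) | COC(=O)[C@]1(C)CC[C@]2(C)CC[C@]3(C)[C@@H]4C=Cc5c(cc6c(c5C)O[C@@]5(C)C7=CC[C@H]8[C@@](C)(CC[C@@]9(C)[C@@H]%10C[C@](C)(C(=O)OC)CC[C@]%10(C)CC[C@]89C)C7=CC(=O)[C@@]5(OC)O6)[C@]4(C)CC[C@@]3(C)[C@@H]2C1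
F7 | step 7 | methyl 8α-H-4α-hydroxy-3,3-dimethoxy-2-oxo-24-nor-D:A-friedooleana-1(10),5-dien-29-oate | COC(=O)[C@]1(C)CC[C@]2(C)CC[C@]3(C)[C@H]4CC=C5[C@](C)(O)C(OC)(OC)C(=O)C=C5[C@]4(C)CC[C@@]3(C)[C@@H]2C1
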